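**Retrosynthetic overview**
- The side chain is cut at C2'–C3': a 2‑vinylchroman core is joined to a (2Z,6E)-vinyl iodide ester by hydroboration/B‑alkyl Suzuki coupling in the last step.
- The pyran ring is the only ring formed (the arene is bought): an enantioselective Pd π‑allyl O‑alkylation of a phenol with a pendant (E)-allylic acetate closes it and sets C2.
- That phenol comes from orsellinaldehyde and a C5 allylic carbonate. The benzylic C–C bond is made by reversing the polarity of the aldehyde carbon (N–H hydrazone as carbanion equivalent, N2 lost), so two natively electrophilic carbons are joined without any later deoxygenation.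
- The vinyl iodide comes from pent‑4‑yn‑1‑ol (carboalumination/iodination, oxidation, Still–Gennari); the C5 unit comes from prenyl acetate (E‑selective SeO2 oxidation).

In the Pd-catalysed ring closure the enantiomer of the Trost ligand is chosen to give the 2S-vinylchroman from the E-acetate.

**Route**

Step 1
Reactants: 1 2,4-dihydroxy-6-methylbenzaldehyde (orsellinaldehyde)
Product: 2 2,4-bis(triisopropylsilyloxy)-6-methylbenzaldehyde
Conditions: TIPSOTf (2.4 equiv), 2,6-lutidine (3 equiv), CH2Cl2, 0 °C → rt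
Reagents that add atoms: triisopropylsilyl trifluoromethanesulfonate, CC(C)[Si](OS(=O)(=O)C(F)(F)F)(C(C)C)C(C)C
Why: Silyl ether formation; the triflate also silylates the hydrogen-bonded ortho-OH, masking both phenols, which would otherwise be O-allylated in step 4.

Step 2
Reactants: 3 3-methylbut-2-en-1-yl acetate (prenyl acetate)
Product: 4 (E)-4-hydroxy-3-methylbut-2-en-1-yl acetate
Conditions: SeO2 (0.5 equiv), t-BuOOH (2 equiv), CH2Cl2, rt
Reagents that add atoms: tert-butyl hydroperoxide, CC(C)(C)OO (source of the new oxygen; selenium dioxide, O=[Se]=O, is the catalytic oxygen carrier)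
Why: Riley allylic oxidation (ene reaction then [2,3]-sigmatropic shift) oxidises only the methyl trans to the CH2OAc chain, giving the E-allylic alcohol with defined olefin geometry.

Step 3
Reactants: 4 (E)-4-hydroxy-3-methylbut-2-en-1-yl acetate
Product: 5 (E)-4-acetoxy-2-methylbut-2-en-1-yl methyl carbonate
Conditions: ClCO2Me, pyridine, CH2Cl2, 0 °C
Reagents that add atoms: methyl chloroformate, COC(=O)Cl
Why: O-acylation to the carbonate gives an allylic leaving group that Pd(0) ionises far faster than the acetate at the other terminus and that releases its own base (methoxide).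

Step 4
Reactants: 2 2,4-bis(triisopropylsilyloxy)-6-methylbenzaldehyde; 5 (E)-4-acetoxy-2-methylbut-2-en-1-yl methyl carbonate
Product: 7 (E)-5-[2,4-bis(triisopropylsilyloxy)-6-methylphenyl]-3-methylpent-2-en-1-yl acetate, via aryl aldehyde N-H hydrazone 6 (not isolated)
Conditions: (i) N2H4·H2O (1.1 equiv), THF, rt, then evaporate; (ii) 5 (1.3 equiv), [Pd(allyl)Cl]2 (2.5 mol %), IPr·HCl (6 mol %), KOt-Bu (15 mol %), THF, 45 °C
Reagents that add atoms: none
Why: Carbonyl polarity reversal: the deprotonated N–H hydrazone acts as a benzylic carbanion (d1) equivalent that C-alkylates the π-allyl-Pd complex at its unsubstituted CH2 terminus and then loses N2 (Wolff–Kishner-type), so the former aldehyde carbon and the allylic carbon, both natively electrophilic, are joined with the E-olefin and the acetate retained (Tsuji–Trost allylation with a hydrazone as alkyl-carbanion surrogate).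

Step 5
Reactants: 7 (E)-5-[2,4-bis(triisopropylsilyloxy)-6-methylphenyl]-3-methylpent-2-en-1-yl acetate
Product: 8 (E)-5-(2,4-dihydroxy-6-methylphenyl)-3-methylpent-2-en-1-yl acetate
Conditions: TBAF (2.2 equiv), AcOH (2.5 equiv), THF, 0 °C
Reagents that add atoms: none
Why: Fluoride desilylation buffered with acetic acid frees both phenols without touching the allylic acetate or promoting acid-mediated cyclisation.

Step 6
Reactants: 8 (E)-5-(2,4-dihydroxy-6-methylphenyl)-3-methylpent-2-en-1-yl acetate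
Product: 9 (S)-2-ethenyl-2,5-dimethyl-3,4-dihydro-2H-chromen-7-ol
Conditions: Pd2(dba)3·CHCl3 (2.5 mol %), DACH-phenyl Trost ligand (7.5 mol %, the antipode that furnishes (S)-9), CH2Cl2 (0.05 M), rt
Reagents that add atoms: none
Why: Trost asymmetric allylic alkylation: Pd ionises the acetate and the ortho-phenol attacks the tertiary allyl terminus (six-membered ring rather than eight), the chiral ligand pocket selecting one enantioface of the E-configured π-allyl and so setting the quaternary C2. The descriptor is S because vinyl outranks the ring CH2; it is the same spatial arrangement as 2R in the target.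

Step 7
Reactants: 10 pent-4-yn-1-ol
Product: 12 (E)-5-iodo-4-methylpent-4-en-1-ol, via alkenylalane 11 (not isolated)
Conditions: AlMe3 (3 equiv), Cp2ZrCl2 (0.25 equiv), CH2Cl2, 0 °C → rt; then I2, THF, −30 °C; aq. K2CO3
Reagents that add atoms: trimethylaluminium, C[Al](C)C; iodine, II
Why: Negishi Zr-catalysed carboalumination adds Me and Al syn across the alkyne (Me to the internal carbon), and iodinolysis with retention gives the E-vinyl iodide.

Step 8
Reactants: 12 (E)-5-iodo-4-methylpent-4-en-1-ol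
Product: 13 (E)-5-iodo-4-methylpent-4-enal
Conditions: Dess–Martin periodinane, CH2Cl2, rt
Reagents that add atoms: none
Why: Dess–Martin oxidation stops cleanly at the aldehyde and leaves the vinyl iodide untouched.

Step 9
Reactants: 13 (E)-5-iodo-4-methylpent-4-enal; 14 methyl 2-[bis(2,2,2-trifluoroethoxy)phosphoryl]propanoate
Product: 15 methyl (2Z,6E)-7-iodo-2,6-dimethylhepta-2,6-dienoate
Conditions: KHMDS, 18-crown-6, THF, −78 °C
Reagents that add atoms: none
Why: Still–Gennari olefination: the electron-poor trifluoroethyl phosphonate with a dissociated potassium counter-ion eliminates under kinetic control to the Z-2-methyl enoate.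

Step 10
Reactants: 9 (S)-2-ethenyl-2,5-dimethyl-3,4-dihydro-2H-chromen-7-ol; 15 methyl (2Z,6E)-7-iodo-2,6-dimethylhepta-2,6-dienoate
Product: 17 methyl (2Z,6E)-9-[(2R)-7-hydroxy-2,5-dimethyl-3,4-dihydro-2H-chromen-2-yl]-2,6-dimethylnona-2,6-dienoate, via B-alkyl-9-BBN adduct 16 (not isolated)
Conditions: 9-BBN-H (2.5 equiv), THF, 0 °C → rt; then 15 (1.2 equiv), PdCl2(dppf) (5 mol %), AsPh3 (10 mol %), Cs2CO3 (3 equiv), DMF/H2O, rt
Reagents that add atoms: none
Why: Anti-Markovnikov hydroboration of the only alkene, then B-alkyl Suzuki–Miyaura coupling with retention of the vinyl iodide geometry, forms C2'–C3' and completes the E,Z-diene chain without touching the C2 stereocentre, the ester or the free phenol (the phenol only consumes one equivalent of borane).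

**Compound list**

1 | 2,4-dihydroxy-6-methylbenzaldehyde (orsellinaldehyde) | Cc1cc(O)cc(O)c1C=O | starting material
2 | 2,4-bis(triisopropylsilyloxy)-6-methylbenzaldehyde | Cc1cc(O[Si](C(C)C)(C(C)C)C(C)C)cc(O[Si](C(C)C)(C(C)C)C(C)C)c1C=O | intermediate
3 | 3-methylbut-2-en-1-yl acetate (prenyl acetate) | CC(=O)OCC=C(C)C | starting material
4 | (E)-4-hydroxy-3-methylbut-2-en-1-yl acetate | CC(=O)OC/C=C(\C)CO | intermediate
5 | (E)-4-acetoxy-2-methylbut-2-en-1-yl methyl carbonate | COC(=O)OC/C(C)=C/COC(C)=O | intermediate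
6 | (E)-[2,4-bis(triisopropylsilyloxy)-6-methylbenzylidene]hydrazine (N–H hydrazone of 2) | Cc1cc(O[Si](C(C)C)(C(C)C)C(C)C)cc(O[Si](C(C)C)(C(C)C)C(C)C)c1/C=N/N | intermediate
7 | (E)-5-[2,4-bis(triisopropylsilyloxy)-6-methylphenyl]-3-methylpent-2-en-1-yl acetate | CC(=O)OC/C=C(\C)CCc1c(C)cc(O[Si](C(C)C)(C(C)C)C(C)C)cc1O[Si](C(C)C)(C(C)C)C(C)C | intermediate
8 | (E)-5-(2,4-dihydroxy-6-methylphenyl)-3-methylpent-2-en-1-yl acetate | CC(=O)OC/C=C(\C)CCc1c(C)cc(O)cc1O | intermediate
9 | (S)-2-ethenyl-2,5-dimethyl-3,4-dihydro-2H-chromen-7-ol | C=C[C@]1(C)CCc2c(C)cc(O)cc2O1 | intermediate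
10 | pent-4-yn-1-ol | C#CCCCO | starting material
11 | dimethylaluminium alkoxide of (E)-5-(dimethylalumanyl)-4-methylpent-4-en-1-ol (alkenylalane) | C[Al](C)OCCC/C(C)=C/[Al](C)C | intermediate
12 | (E)-5-iodo-4-methylpent-4-en-1-ol | OCCC/C(C)=C/I | intermediate
13 | (E)-5-iodo-4-methylpent-4-enal | O=CCC/C(C)=C/I | intermediate
14 | methyl 2-[bis(2,2,2-trifluoroethoxy)phosphoryl]propanoate | COC(=O)C(C)P(=O)(OCC(F)(F)F)OCC(F)(F)F | starting material
15 | methyl (2Z,6E)-7-iodo-2,6-dimethylhepta-2,6-dienoate | COC(=O)/C(C)=C\CC/C(C)=C/I | intermediate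
16 | B-{2-[(2R)-2,5-dimethyl-7-(9-BBN-oxy)chroman-2-yl]ethyl}-9-borabicyclo[3.3.1]nonane | B1(CC[C@]2(C)CCc3c(C)cc(OB4C5CCCC4CCC5)cc3O2)C2CCCC1CCC2 | intermediate
17 | methyl (2Z,6E)-9-[(2R)-7-hydroxy-2,5-dimethyl-3,4-dihydro-2H-chromen-2-yl]-2,6-dimethylnona-2,6-dienoate | COC(=O)/C(C)=C\CC/C(C)=C/CC[C@]1(C)CCc2c(C)cc(O)cc2O1 | target

**Step count**

Total: 10 steps. Longest linear sequence: 6 steps (3 → 4 → 5 → 7 → 8 → 9 → 17; steps 2, 3, 4, 5, 6, 10).

**Steps most likely to fail, with fallbacks**

Step 4 (hydrazone C-allylation). The aldehyde is 2,6-disubstituted and electron-rich. N-allylation, a second ionisation of the product acetate, or syn/anti scrambling of the 2-methyl-substituted π-allyl (E/Z erosion) could lower yield or geometric purity, and geometric purity matters for step 6. The fallback sets out from 2 and comes back at 7 with normal-polarity chemistry. Wittig reaction of 2 with 1-(triphenylphosphoranylidene)propan-2-one (toluene, 110 °C) gives (E)-4-[2,4-bis(triisopropylsilyloxy)-6-methylphenyl]but-3-en-2-one F1. Hydrogenation (H2, Pd/C, EtOAc) gives 4-[2,4-bis(triisopropylsilyloxy)-6-methylphenyl]butan-2-one F2. Horner–Wadsworth–Emmons reaction with triethyl phosphonoacetate/NaH gives ethyl (E)-5-[2,4-bis(triisopropylsilyloxy)-6-methylphenyl]-3-methylpent-2-enoate F3, with the minor Z-isomer removed by chromatography. DIBAL-H reduces it to (E)-5-[2,4-bis(triisopropylsilyloxy)-6-methylphenyl]-3-methylpent-2-en-1-ol F4, and Ac2O/pyridine returns 7.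

Step 6 (asymmetric ring closure). The sense and level of induction depend on ligand antipode, olefin geometry and medium acidity, and the acetate ionises more slowly than the carbonates used in the closest precedents. The fallback sets out from 7 and comes back at 9, replacing π-allyl chemistry with a stereospecific epoxide opening. Shi epoxidation of 7 (D-fructose-derived ketone, Oxone, pH 10.5, 0 °C) gives [(2R,3R)-3-{2-[2,4-bis(triisopropylsilyloxy)-6-methylphenyl]ethyl}-3-methyloxiran-2-yl]methyl acetate F5. TBAF/AcOH frees the phenols to give [(2R,3R)-3-[2-(2,4-dihydroxy-6-methylphenyl)ethyl]-3-methyloxiran-2-yl]methyl acetate F6. Catalytic CSA (CH2Cl2, 0 °C) makes the ortho-phenol open the epoxide at its tertiary carbon with inversion, giving (R)-2-hydroxy-2-[(S)-7-hydroxy-2,5-dimethylchroman-2-yl]ethyl acetate F7. K2CO3/MeOH gives (R)-1-[(S)-7-hydroxy-2,5-dimethylchroman-2-yl]ethane-1,2-diol F8. NaIO4 cleaves it to (S)-7-hydroxy-2,5-dimethylchroman-2-carbaldehyde F9, and Ph3P=CH2 (2.2 equiv) returns 9.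

Step 10 (B-alkyl Suzuki). The borane sits next to a quaternary centre, the phenol is free, and protodeboronation or slow transmetalation could intervene. The fallback sets out from 9 and comes back at 17 by cross-electrophile coupling instead of organoboron coupling. Hydroboration–oxidation (9-BBN-H, then NaOH/H2O2) gives (S)-2-(2-hydroxyethyl)-2,5-dimethylchroman-7-ol F10. Appel iodination (I2, PPh3, imidazole) gives (S)-2-(2-iodoethyl)-2,5-dimethylchroman-7-ol F11. Ni-catalysed reductive coupling of F11 with 15 (NiBr2·glyme, 4,4'-di-tert-butyl-2,2'-bipyridine, Mn, DMA, rt) gives 17.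

**Further compounds**

F1 | step 4 | (E)-4-[2,4-bis(triisopropylsilyloxy)-6-methylphenyl]but-3-en-2-one | CC(=O)/C=C/c1c(C)cc(O[Si](C(C)C)(C(C)C)C(C)C)cc1O[Si](C(C)C)(C(C)C)C(C)C
F2 | step 4 | 4-[2,4-bis(triisopropylsilyloxy)-6-methylphenyl]butan-2-one | CC(=O)CCc1c(C)cc(O[Si](C(C)C)(C(C)C)C(C)C)cc1O[Si](C(C)C)(C(C)C)C(C)C
F3 | step 4 | ethyl (E)-5-[2,4-bis(triisopropylsilyloxy)-6-methylphenyl]-3-methylpent-2-enoate | CCOC(=O)/C=C(\C)CCc1c(C)cc(O[Si](C(C)C)(C(C)C)C(C)C)cc1O[Si](C(C)C)(C(C)C)C(C)C
F4 | step 4 | (E)-5-[2,4-bis(triisopropylsilyloxy)-6-methylphenyl]-3-methylpent-2-en-1-ol | OC/C=C(\C)CCc1c(C)cc(O[Si](C(C)C)(C(C)C)C(C)C)cc1O[Si](C(C)C)(C(C)C)C(C)C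
F5 | step 6 | [(2R,3R)-3-{2-[2,4-bis(triisopropylsilyloxy)-6-methylphenyl]ethyl}-3-methyloxiran-2-yl]methyl acetate | CC(=O)OC[C@H]1O[C@]1(C)CCc1c(C)cc(O[Si](C(C)C)(C(C)C)C(C)C)cc1O[Si](C(C)C)(C(C)C)C(C)C
F6 | step 6 | [(2R,3R)-3-[2-(2,4-dihydroxy-6-methylphenyl)ethyl]-3-methyloxiran-2-yl]methyl acetate | CC(=O)OC[C@H]1O[C@]1(C)CCc1c(C)cc(O)cc1O
F7 | step 6 | (R)-2-hydroxy-2-[(S)-7-hydroxy-2,5-dimethylchroman-2-yl]ethyl acetate | CC(=O)OC[C@@H](O)[C@]1(C)CCc2c(C)cc(O)cc2O1
F8 | step 6 | (R)-1-[(S)-7-hydroxy-2,5-dimethylchroman-2-yl]ethane-1,2-diol | OC[C@@H](O)[C@]1(C)CCc2c(C)cc(O)cc2O1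
F9 | step 6 | (S)-7-hydroxy-2,5-dimethylchroman-2-carbaldehyde | O=C[C@]1(C)CCc2c(C)cc(O)cc2O1
F10 | step 10 | (S)-2-(2-hydroxyethyl)-2,5-dimethylchroman-7-ol | OCC[C@]1(C)CCc2c(C)cc(O)cc2O1
F11 | step 10 | (S)-2-(2-iodoethyl)-2,5-dimethylchroman-7-ol | ICC[C@]1(C)CCc2c(C)cc(O)cc2O1
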